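The numbers in the tables are calculated with made-up constants; the scatter is artificial.

Solid substrate left of its charge stands at 48% in Thursday's flask at 120 min and at 47% in Monday's at 2.00 h. Use these two amounts to weigh topping up Thursday's flask to Monday's reagent before it runs on.

| flask | solid substrate | reagent | remark | time |
|---|---|---|---|---|
| Thursday's | 20 mM | 20 mM | the very flask that is asked about, followed so far |  |
| Monday's | 20 mM | 30 mM | run made earlier |  |
| flask | 20 mM | 20.0 mM |  | 6.0 h |

Thursday's run (percent of the solid substrate charged)

| time / min | solid substrate / % | product / % |
|---|---|---|
| 15.0 | 89 | 0 |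
| 40.0 | 75 | 2 |
| 80.0 | 57 | 0 |
| 120 | 48 | 0 |

Monday's run (percent of the solid substrate charged)

| time / h | solid substrate / % | product / % |
|---|---|---|
| 0.667 | 76 | 0 |
| 1.33 | 57 | 0 |
| 2.00 | 47 | 0 |
| 2.50 | 37 | 3 |

(standard deviation of a reading: 1.5 percentage points)

- as a solid, counted per litre of solution: solid substrate
- at the start none of the solid substrate is in solution

- amount of solid substrate in percent of the solid substrate charged, at 40 min, 2.0 h and 6.0 h

Reckon Thursday's 0.367 h⁻¹ as the loss constant, the apparent first-order constant: the natural logarithm of one over the fraction of solid left, divided by the time. Monday's flask, with 30 mM of reagent against 20 mM, gives 0.378 h⁻¹. Its reading differs by 1 percentage point against a scatter of 1.5 points, so the extra reagent shows no gain in solid lost up to 2.00 h. No pair of readings stands beyond that time, so the top-up stays an open question for the later hours. Reckon on, then, for the flask as asked, with 20.0 mM of reagent.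

Now watch the drift. At 40.0 min Thursday's constant read 0.432 h⁻¹, higher than at 120 min, so the loss is slowing. Carried to 6.0 h, the constant leaves 11.1% of the solid. Commit to that as the low side, and take 75% and 48% as they were read for the earlier times.

The forecast gives 75.5%, 47.5% and 11%, holding that “solid loss is dissolution, independent of reagent”.

The flask gives 75.9%, 45.6% and 11.5%.

    starting material + reagent → intermediate + by-product (k = 2.00 M⁻¹ h⁻¹)
    intermediate → product (k = 0.110 h⁻¹)
    solid substrate ⇌ starting material, rate k3*(cs3 - [starting material]) while solid is left; crystals form when [starting material] > cs3 (solubility = 17.0 mM, k = 0.500 h⁻¹)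

In Thursday's flask, going into solution ran through to 6.0 h, turning over 88.5% of the charge with its midpoint at 1.46 h. The reaction of starting material with reagent ran later than that, with its midpoint at 3.63 h, and at 6.00 h intermediate held 9.64% of the charge and product 2.83%. The flask's loss constant over 6.0 h comes to 0.360 h⁻¹, lower than 0.367 h⁻¹. With half the reagent, solid substrate stands at 15.3% at 6.0 h, 4.3 points above the forecast's figure, a loss constant of 0.313 h⁻¹.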